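A first-order flask cannot do what these two do: its share turned at a given time is the same for every charge, yet at 14 min the spring run stands at 28.7% and the summer run at 12.0%.

| flask | starting material | time |
|---|---|---|
| spring | 0.800 M |  |
| summer | 0.400 M |  |
| noon | 0.120 M | 22 min |

| run | time / min | [product] / M |
|---|---|---|
| spring run | 0.88 | 0 |
| spring run | 1.4 | 0.007 |
| spring run | 2.2 | 0 |
| spring run | 3.5 | 0 |
| spring run | 5.5 | 0.023 |
| spring run | 8.8 | 0.069 |
| spring run | 14 | 0.230 |
| spring run | 22 | 0.598 |
| summer run | 0.88 | 0 |
| summer run | 1.4 | 0.001 |
| summer run | 2.2 | 0 |
| summer run | 3.5 | 0 |
| summer run | 5.5 | 0.003 |
| summer run | 8.8 | 0.007 |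
| summer run | 14 | 0.048 |
| summer run | 22 | 0.109 |

(each reading ± 0.01 M)

1. reaction order in [starting material] at the outset, round the charge of the spring run, defined at two percent of the starting material turned into product (one fixed amount of product, the same in the runs compared)
2. product in the noon run at 22 min, as a share of the starting material charged
3. which of these the readings show (nothing beyond the main steps / the product speeds the reaction / two substrates go astray together / the product binds the substrate)

- Overall: starting material -> product.
- Constant volume, constant temperature.
- An order is taken over about fifteen percent of the charge, up and down.

So I take product to help make product (autocatalysis) and write the rate as [starting material] times (u + g[product]). Two times follow: T = 1/u, the unaided time, and τ = 1/(gc), the aided time at charge c. From 14 min to 22 min in the spring run, the rise in ln of the odds (product over charge less product), per minute and per charge, reads as the growth constant g = 0.311 M⁻¹ min⁻¹; the summer run reads 0.316 M⁻¹ min⁻¹.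

While product is a small share of the charge, that share is about (τ/T)(exp(t/τ) − 1). The summer reading at 14 min, with τ = 8.03 min, gives T = 316 min. For the noon run τ is 26.8 min, so I reckon 10.8% at 22 min. At one fixed amount of product my rate law is first order in [starting material], so I expect an order near 1.

The forecast gives 0.95, 7.5% and "the product speeds the reaction", holding that “yield also rises strongly with charge”, and its noon share is lower than mine.

The noon run gives 12.5%, more than my 10.8%; the order is 0.96, and the answer to the third question is that the product speeds the reaction. With the same amount of product made, the summer rate is 0.0036 M min⁻¹ against 0.0072 M min⁻¹ in the spring run.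

    starting material ⇌ intermediate (0.09000 min⁻¹, 0.4266 min⁻¹)
    intermediate → product (0.02664 min⁻¹)
    starting material + product → 2 product (0.3804 M⁻¹ min⁻¹)

As product goes from a quarter to half of the charge, the odds rise 3-fold, which in my rate law, with the unaided term left out, takes ln 3 aided times. With g that is 4.41 min in the spring run, where the flask takes 4.22 min, and 8.82 min in the summer run, where the flask takes 7.95 min.

The earlier runs and the new flask stem from a simulated flask with made-up constants; the scatter is artificial.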